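**Assumption:** the target is all‑E (6R)‑α‑zeacarotene [(6R)‑7',8'‑dihydro‑ε,ψ‑carotene]; carotenoid locants are used (C6 = ring stereocentre, primed locants = acyclic end), and Oxone is counted as KHSO5.

**Retrosynthetic overview**
- C11=C12 (last bond): Wittig reaction of the (R)‑ε‑C15 phosphonium salt with an acyclic C25 polyenal.
- C11'=C12': mono‑Wittig reaction of farnesyltriphenylphosphonium bromide with the symmetrical C10 trienedial.
- C15 salt ⇐ vinyl carbinol ⇐ (R)‑α‑ionone (vinyl Grignard, then PPh3·HBr with allylic transposition).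
- C6 stereocentre: a C–O bond‑forming kinetic resolution of cheap racemic α‑ionone, in which a chiral dioxirane epoxidises the (S)‑enantiomer and leaves the (R)‑enantiomer.
- Rings: none is formed; the only ring (trimethylcyclohexene) is bought with α‑ionone.

**Route**

Step 1
Reactants: 1 (±)‑α‑ionone
Product: 2 (R)‑α‑ionone
Conditions: Shi ketone (30 mol%, enantiomer leaving (R)‑2 unreacted), Oxone (0.5 equiv = 1.0 equiv KHSO5, slow addition), K2CO3, Bu4NHSO4 (cat.), MeCN–DMM / aq. Na2B4O7–EDTA (pH 10.5), −10 → 0 °C, stopped at ca. 60% conversion (chiral GC); SiO2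
Reagents that add atoms: none
Why: Proposed new method: oxidative kinetic resolution of an α‑ionone by a chiral dioxirane (closest known reaction: Shi ketone/Oxone asymmetric epoxidation and its kinetic resolution of 1,6‑disubstituted cyclohexenes) – the dioxirane transfers oxygen through a spiro transition state only to the electron‑rich ring C4=C5 bond (the enone C7=C8 is inert to electrophilic dioxiranes), the catalyst's preferred alkene face coincides with the substrate's preferred face (syn to the pseudo‑axial side chain, anti to the axial C1 methyl) only in the (S)‑enantiomer, so (S)‑1 is drained as its cis‑epoxide by C–O bond formation and (R)‑2 is left with C6 untouched, reaching ≥98% ee at ca. 60% conversion if the selectivity factor is ≥20.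

Step 2
Reactants: 2 (R)‑α‑ionone
Product: 3 (1E)‑3‑methyl‑1‑[(1R)‑2,6,6‑trimethylcyclohex‑2‑en‑1‑yl]penta‑1,4‑dien‑3‑ol (vinyl‑α‑ionol; 6R; both C9 epimers)
Conditions: vinylMgBr (1.3 equiv), THF, −20 → 0 °C; aq. NH4Cl
Reagents that add atoms: vinylmagnesium bromide, C=C[Mg]Br
Why: Grignard 1,2‑addition to the enone carbonyl is fast at low temperature and does not touch C6, and the new C9 carbinol centre is an inconsequential epimer mixture that is erased in step 3.

Step 3
Reactants: 3 vinyl‑α‑ionol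
Product: 4 [(2E,4E)‑3‑methyl‑5‑[(1R)‑2,6,6‑trimethylcyclohex‑2‑en‑1‑yl]penta‑2,4‑dien‑1‑yl]triphenylphosphonium bromide
Conditions: PPh3·HBr (1.05 equiv), MeOH, 0 °C → rt, 24 h; recrystallised (EtOAc) to remove the 2Z isomer
Reagents that add atoms: triphenylphosphine hydrobromide, [Br-].[PH+](c1ccccc1)(c1ccccc1)c1ccccc1
Why: Acid ionisation of the tertiary allylic alcohol and capture of the allyl cation by PPh3 at the unhindered terminus C11 (SN1/SN2' allylic transposition, the standard C15 Wittig‑salt formation of the ionone series) leaves the C6–H centre uninvolved.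

Step 4
Reactants: 5 (2E,6E)‑farnesyl bromide
Product: 6 [(2E,6E)‑3,7,11‑trimethyldodeca‑2,6,10‑trien‑1‑yl]triphenylphosphonium bromide
Conditions: PPh3 (1.05 equiv), toluene, rt, 24 h; Et2O trituration
Reagents that add atoms: triphenylphosphine, c1ccc(cc1)P(c1ccccc1)c1ccccc1
Why: SN2 quaternisation of PPh3 by a primary allylic bromide is clean at room temperature and keeps the 2E,6E geometry.

Step 5
Reactants: 6 farnesyltriphenylphosphonium bromide; 7 (2E,4E,6E)‑2,7‑dimethylocta‑2,4,6‑trienedial (3 equiv)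
Product: 10 (2E,4E,6E,8E,10E,14E)‑2,7,11,15,19‑pentamethylicosa‑2,4,6,8,10,14,18‑heptaenal, via farnesylidene ylide 8 (not isolated), via 8Z aldehyde isomer 9 (not isolated)
Conditions: NaHMDS (1.0 equiv), THF, −78 °C; cannulated into 7, THF, −78 → 0 °C; then n‑heptane, 90 °C, N2, dark (Z→E); SiO2 (excess 7 recovered)
Reagents that add atoms: none
Why: Wittig olefination with inverse addition to excess dialdehyde gives mono‑condensation at one formyl group (as in the classical farnesyl + C10‑dial carotene syntheses), and the sterically hindered cis isomer at the new C11'=C12' bond relaxes thermally to the all‑E polyenal.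

Step 6
Reactants: 4 (R)‑ε‑C15 phosphonium bromide; 10 acyclic C25 aldehyde
Product: 13 (6R)‑α‑zeacarotene [all‑E (6R)‑7',8'‑dihydro‑ε,ψ‑carotene], via C15 ylide 11 (not isolated), via 11Z‑α‑zeacarotene 12 (not isolated)
Conditions: NaOMe (1.1 equiv), CH2Cl2/MeOH, 0 °C → rt; then n‑heptane, reflux, N2, dark (Z→E); crystallised (CH2Cl2/MeOH), all under Ar
Reagents that add atoms: none
Why: Wittig olefination of the non‑enolisable polyenal 10 by the conjugated ylide 11 forges C11=C12, the hindered 11Z portion equilibrates thermally to all‑E, and the C6 stereocentre is carried through unchanged because C6–H is not deprotonated under these mild conditions.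

**Compound list**
1 | (±)‑α‑ionone, (3E)‑4‑(2,6,6‑trimethylcyclohex‑2‑en‑1‑yl)but‑3‑en‑2‑one, racemate | CC(=O)/C=C/C1C(C)=CCCC1(C)C | starting material
2 | (R)‑α‑ionone, (3E)‑4‑[(1R)‑2,6,6‑trimethylcyclohex‑2‑en‑1‑yl]but‑3‑en‑2‑one | CC(=O)/C=C/[C@H]1C(C)=CCCC1(C)C | intermediate
3 | (1E)‑3‑methyl‑1‑[(1R)‑2,6,6‑trimethylcyclohex‑2‑en‑1‑yl]penta‑1,4‑dien‑3‑ol (6R; C9 epimers) | C=CC(C)(O)/C=C/[C@H]1C(C)=CCCC1(C)C | intermediate
4 | [(2E,4E)‑3‑methyl‑5‑[(1R)‑2,6,6‑trimethylcyclohex‑2‑en‑1‑yl]penta‑2,4‑dien‑1‑yl]triphenylphosphonium bromide | [Br-].c1ccccc1[P+](c1ccccc1)(c1ccccc1)C/C=C(C)/C=C/[C@H]1C(C)=CCCC1(C)C | intermediate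
5 | (2E,6E)‑farnesyl bromide, (2E,6E)‑1‑bromo‑3,7,11‑trimethyldodeca‑2,6,10‑triene | CC(C)=CCC/C(C)=C/CC/C(C)=C/CBr | starting material
6 | [(2E,6E)‑3,7,11‑trimethyldodeca‑2,6,10‑trien‑1‑yl]triphenylphosphonium bromide | CC(C)=CCC/C(C)=C/CC/C(C)=C/C[P+](c1ccccc1)(c1ccccc1)c1ccccc1.[Br-] | intermediate
7 | (2E,4E,6E)‑2,7‑dimethylocta‑2,4,6‑trienedial (C10 dialdehyde) | O=C/C(C)=C/C=C/C=C(C)/C=O | starting material
8 | [(2E,6E)‑3,7,11‑trimethyldodeca‑2,6,10‑trien‑1‑ylidene]triphenylphosphorane (farnesylidene ylide) | CC(C)=CCC/C(C)=C/CC/C(C)=C/C=P(c1ccccc1)(c1ccccc1)c1ccccc1 | intermediate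
9 | (2E,4E,6E,8Z,10E,14E)‑2,7,11,15,19‑pentamethylicosa‑2,4,6,8,10,14,18‑heptaenal (cis at carotenoid C11'=C12') | CC(C)=CCC/C(C)=C/CC/C(C)=C/C=C\C(C)=C\C=C\C=C(C)\C=O | intermediate
10 | (2E,4E,6E,8E,10E,14E)‑2,7,11,15,19‑pentamethylicosa‑2,4,6,8,10,14,18‑heptaenal (acyclic C25 aldehyde) | CC(C)=CCC/C(C)=C/CC/C(C)=C/C=C/C(C)=C/C=C/C=C(C)/C=O | intermediate
11 | [(2E,4E)‑3‑methyl‑5‑[(1R)‑2,6,6‑trimethylcyclohex‑2‑en‑1‑yl]penta‑2,4‑dien‑1‑ylidene]triphenylphosphorane | c1ccccc1P(c1ccccc1)(c1ccccc1)=C/C=C(C)/C=C/[C@H]1C(C)=CCCC1(C)C | intermediate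
12 | (6R,11Z)‑7',8'‑dihydro‑ε,ψ‑carotene (11Z isomer of the target) | CC(C)=CCC/C(C)=C/CC/C(C)=C/C=C/C(C)=C/C=C/C=C(C)/C=C\C=C(C)\C=C\[C@H]1C(C)=CCCC1(C)C | intermediate
13 | (6R)‑α‑zeacarotene, all‑E (6R)‑7',8'‑dihydro‑ε,ψ‑carotene | CC(C)=CCC/C(C)=C/CC/C(C)=C/C=C/C(C)=C/C=C/C=C(C)/C=C/C=C(C)/C=C/[C@H]1C(C)=CCCC1(C)C | target

**Totals**
Total step count: 6. Longest linear sequence: 4 (steps 1, 2, 3, 6 from α‑ionone); the other branch is steps 4, 5, 6.

**Three steps most likely to fail**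

Step 1 (the proposed new resolution). The selectivity factor may be too low, or the hindered ring alkene may react slowly. The sense is checked on the first run by optical rotation, since (R)‑α‑ionone is dextrorotatory; this fixes which of the two enantiomers of the Shi ketone is used. Fallback with known chemistry (enzymatic resolution at the alcohol stage), setting out from 1 and coming back at 2:
- 1 is reduced (NaBH4, CeCl3, MeOH) to α‑ionol F1 as two racemic diastereomers.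
- These are esterified (4‑nitrobenzoyl chloride, pyridine) and separated by fractional crystallisation to give the racemic (6R*,9S*) α‑ionyl 4‑nitrobenzoate F2.
- Saponification (KOH, MeOH) gives racemic (6R*,9S*)‑α‑ionol F3.
- Lipase PS with vinyl acetate in t‑BuOMe acetylates the 9R alcohol to (6S,9R)‑α‑ionyl acetate F5 and leaves (6R,9S)‑α‑ionol F4.
- F4 is separated on silica and oxidised (MnO2, CH2Cl2) to 2.

Step 5 (mono‑olefination of a symmetrical dialdehyde). Double condensation to ζ‑carotene and loss of material in the statistical mixture are the risks. Fallback, setting out from 7 and coming back at 10: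
- 7 is desymmetrised first with neopentyl glycol (1 equiv, PPTS, toluene) to the C10 dialdehyde mono‑acetal F6; unreacted 7 is recycled.
- F6 is condensed with ylide 8 (from 6, NaHMDS, THF) to the acyclic C25 acetal F7.
- The acetal is cleaved (aq. oxalic acid, THF) and the product isomerised thermally to 10.

Step 6 (final Wittig reaction). Risks are a poor E/Z ratio at C11=C12, a sluggish reaction of the C15 ylide, or loss of material on handling the air‑sensitive hydrocarbon. Fallback with reversed polarity, setting out from 2 and 10 and coming back at 13: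
- 2 is homologated with diethyl cyanomethylphosphonate (NaH, THF, Horner–Wadsworth–Emmons) to (2E,4E)‑3‑methyl‑5‑[(1R)‑2,6,6‑trimethylcyclohex‑2‑en‑1‑yl]penta‑2,4‑dienenitrile F8.
- F8 is reduced (DIBAL‑H, then aqueous acid) to the C15 aldehyde F9.
- 10 is reduced (NaBH4, MeOH) to the acyclic C25 alcohol F10 and converted (PPh3·HBr, MeOH) into the acyclic C25 phosphonium bromide F11.
- Wittig reaction of F11 with F9 (NaOMe, CH2Cl2) and thermal isomerisation give 13; the chiral fragment is now the electrophile.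

**Further compounds**
F1 | step 1 | α‑ionol, (3E)‑4‑(2,6,6‑trimethylcyclohex‑2‑en‑1‑yl)but‑3‑en‑2‑ol, mixture of the two racemic diastereomers | CC(O)/C=C/C1C(C)=CCCC1(C)C
F2 | step 1 | racemic (6R*,9S*)‑α‑ionyl 4‑nitrobenzoate (one enantiomer drawn) | C[C@H](OC(=O)c1ccc(cc1)[N+](=O)[O-])/C=C/[C@H]1C(C)=CCCC1(C)C
F3 | step 1 | racemic (6R*,9S*)‑α‑ionol (one enantiomer drawn) | C[C@H](O)/C=C/[C@H]1C(C)=CCCC1(C)C
F4 | step 1 | (6R,9S)‑α‑ionol, (2S,3E)‑4‑[(1R)‑2,6,6‑trimethylcyclohex‑2‑en‑1‑yl]but‑3‑en‑2‑ol, single enantiomer | C[C@H](O)/C=C/[C@H]1C(C)=CCCC1(C)C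
F5 | step 1 | (6S,9R)‑α‑ionyl acetate | C[C@@H](OC(C)=O)/C=C/[C@@H]1C(C)=CCCC1(C)C
F6 | step 5 | (2E,4E,6E)‑7‑(5,5‑dimethyl‑1,3‑dioxan‑2‑yl)‑2‑methylocta‑2,4,6‑trienal | O=C/C(C)=C/C=C/C=C(C)/C1OCC(C)(C)CO1
F7 | step 5 | 5,5‑dimethyl‑1,3‑dioxane acetal of aldehyde 10 | CC(C)=CCC/C(C)=C/CC/C(C)=C/C=C/C(C)=C/C=C/C=C(C)/C1OCC(C)(C)CO1
F8 | step 6 | (2E,4E)‑3‑methyl‑5‑[(1R)‑2,6,6‑trimethylcyclohex‑2‑en‑1‑yl]penta‑2,4‑dienenitrile | N#C/C=C(C)/C=C/[C@H]1C(C)=CCCC1(C)C
F9 | step 6 | (2E,4E)‑3‑methyl‑5‑[(1R)‑2,6,6‑trimethylcyclohex‑2‑en‑1‑yl]penta‑2,4‑dienal | O=C/C=C(C)/C=C/[C@H]1C(C)=CCCC1(C)C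
F10 | step 6 | (2E,4E,6E,8E,10E,14E)‑2,7,11,15,19‑pentamethylicosa‑2,4,6,8,10,14,18‑heptaen‑1‑ol | CC(C)=CCC/C(C)=C/CC/C(C)=C/C=C/C(C)=C/C=C/C=C(C)/CO
F11 | step 6 | [(2E,4E,6E,8E,10E,14E)‑2,7,11,15,19‑pentamethylicosa‑2,4,6,8,10,14,18‑heptaen‑1‑yl]triphenylphosphonium bromide | CC(C)=CCC/C(C)=C/CC/C(C)=C/C=C/C(C)=C/C=C/C=C(C)/C[P+](c1ccccc1)(c1ccccc1)c1ccccc1.[Br-]
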